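If free base pays for the reaction, the number to watch is free base charged over electrophile charged. In the flask called south, 22.0 mM of free base meets 20 mM of electrophile, so this stands at 1.10. I call it the base cover.

in all of them: electrophile 20 mM
- delta: free base 45 mM; protonated nucleophile 22 mM; run made earlier
- eta: free base 100 mM; protonated nucleophile 22 mM; run made earlier
- north-east: free base 88.0 mM; protonated nucleophile 22.0 mM; time 2.5 h
- north: free base 44.0 mM; protonated nucleophile 22.0 mM; time 2.5 h
- south: free base 22.0 mM; protonated nucleophile 22.0 mM; time 2.5 h

| run | time / h | electrophile / % | target / % |
|---|---|---|---|
| delta | 0.500 | 3.5 | 66.3 |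
| delta | 1.00 | 2.8 | 61.8 |
| delta | 1.50 | 3.2 | 58.6 |
| delta | 2.00 | 2.8 | 55.6 |
| delta | 2.50 | 2.6 | 54.4 |
| eta | 0.500 | 1.1 | 27.3 |
| eta | 1.00 | 0.8 | 10.3 |
| eta | 1.50 | 0.5 | 4.7 |
| eta | 2.00 | 0.6 | 2.4 |
| eta | 2.50 | 0.4 | 1.4 |

(readings scatter by 0.3 percentage points)

* part of the electrophile that has reacted at the end, north-east
* part of the electrophile that has reacted at the end, north
* part of the electrophile that has reacted at the end, south
* what raising the concentration of free base from its lowest to its highest value here does to the part of the electrophile that has reacted (changes below 5 percentage points count as none) (it rises / no change / it falls)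

- what has gone from electrophile into another species counts as reacted, even if it can come back

The bench rule says that, with electrophile and protonated nucleophile charged alike, equal cover means an equal flask. North has a cover of 2.20 against 2.25 in delta, so I take delta's last electrophile reading, 2.6%, and expect 97.4% reacted. North-east, at 4.40, lies nearer eta, so I expect about 99.6%. Reacted does not mean target, though: in delta the target reads 66.3% falling to 54.4% while the electrophile reads 3.5% falling to 2.6%, so target is going on into something else.

The rule stops as the cover nears one, and south's cover is about half of delta's, outside both runs. Its spare base, charge minus electrophile, is 2.00 mM, which is 0.0800 of delta's. Electrophile left times spare base reads about twice as large in delta as in eta, so this scaling is crude. It leaves 16.0% to 32.5% of south's electrophile unreacted. Even the lower end puts south more than 5 percentage points behind north-east, so I say the part reacted rises with base.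

The forecast, higher on south than my range, gives 99.3% for north-east, 97.2% for north and 86% for south, and for the trend it rises: “The part reacted therefore rises with base”. The flask gives 99.6% for north-east, 97.3% for north and 87.7% for south, so it rises, by 12 points, and south ends above the 84.0% at the top of my range.

    electrophile + nucleophile → acid set free + target (k = 1.22 M⁻¹ s⁻¹)
    nucleophile + acid set free ⇌ protonated nucleophile, settled at all times (K = 2.60 × 10⁵ M⁻¹)
    acid set free + free base ⇌ salt of the base, settled at all times (K = 1.80 × 10⁵ M⁻¹)
    free base + target → over-reaction product (k = 0.0134 M⁻¹ s⁻¹)
    electrophile ⇌ dormant form (K = 2.30, k = 0.00117 s⁻¹)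

South's cover of 1.10 ends with free base, the limiting reagent, at 0.27% of its charge, while 28.6% of the electrophile sits as dormant form, counted as reacted. The neighbour flask is south with 80 mM of electrophile, so its cover is 27.5%. Its free base ends at 0.0945% of charge, and its target stands at 17.3%, below the cover. Its part reacted is 75.0% of the electrophile charged, and its dormant form stands at 57.7% of that charge.

The readings are calculated on assumed constants; the scatter is artificial.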